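**Strategy.** The target is cut at two bonds, the C8–O ether to C4' of ring B and the C7–OAc bond, which returns two molecules of one phenol, (E)-2,6-dimethoxy-4-(prop-1-enyl)phenol, and acetic acid. The key step oxidises that phenol so that the oxygen of one molecule (future ring B) couples to C8 of another, then adds acetic acid under a chiral phosphoric acid to C7 of the ring A para-quinone methide formed. It exploits the C4 oxygen para to C7 on ring A, the C7=C8 double bond, and the C3/C5 methoxy groups of both rings, which block ortho coupling. The precursor is the unprotected E-propenylphenol; methylation of the ring A C4 hydroxyl finishes the synthesis.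

Key step: step 2

Numbering: ring A is the 3,4,5-trioxygenated ring carrying the C7–C8–C9 chain (C7 benzylic, C9 methyl); ring B is the propenyl ring, bonded through its C4' oxygen to C8. The target is the threo (7R,8R) isomer.

Assumption: the sense of induction of the binaphthyl phosphoric acid on this quinone methide cannot be derived from precedent; the acid enantiomer that delivers acetate to the Re face of C7 is chosen from the outcome of the first run.

Step 1
Reactants: 1 4-allyl-2,6-dimethoxyphenol
Product: 2 (E)-2,6-dimethoxy-4-(prop-1-enyl)phenol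
Conditions: RuHCl(CO)(PPh3)3 (1 mol%), toluene, 80 °C, Ar
Reagents that add atoms: none
Why: Metal hydride-catalysed alkene isomerisation (hydride insertion, then β-hydride elimination toward the benzylic carbon) by a divalent ruthenium hydride that tolerates free phenols moves the terminal double bond into conjugation, the E-styrene being favoured thermodynamically; no stereocentre is formed and residual Z isomer is removed by chromatography.

Step 2
Reactants: 2 (E)-2,6-dimethoxy-4-(prop-1-enyl)phenol (two molecules); 3 acetic acid
Product: 5 (1R,2R)-1-(4-hydroxy-3,5-dimethoxyphenyl)-2-{2,6-dimethoxy-4-[(E)-prop-1-enyl]phenoxy}propyl acetate, via quinone methide 4 (not isolated)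
Conditions: Ag2O (0.6 equiv), 4 Å MS, CH2Cl2, rt, dark; filter under Ar; then AcOH (3 equiv), 3,3'-bis(2,4,6-triisopropylphenyl)-1,1'-binaphthalene-2,2'-diyl hydrogen phosphate (10 mol%, enantiomer giving 7R), CH2Cl2–toluene, −40 °C; cold pH 7 work-up
Reagents that add atoms: acetic acid (3), CC(=O)O
Why: Proposed new method: Ag2O removes one electron from each phenol to give a phenoxyl radical with spin on the phenol oxygen and on C8; the oxygen of one radical bonds to C8 of another to give para-quinone methide 4, and once silver and the water of oxidation are removed, the chiral phosphoric acid, hydrogen-bonded to the quinone methide carbonyl and to acetic acid, should deliver acetate to the Re face of C7 in a 1,6-addition that rearomatises ring A. The closest known reactions are the racemic Ag2O-mediated 8-O-4' coupling of this phenol with capture of the quinone methide by water or alcohols, and chiral phosphoric acid-catalysed 1,6-additions of heteroatom nucleophiles to para-quinone methides; their union with a carboxylic acid nucleophile on a quinone methide that already carries a stereocentre is untested. No ring is closed. C8 is formed in the radical coupling without control, so 4 is racemic, while C7 is set by the catalyst: (8R)-4 leads to threo (7R,8R)-5 and (8S)-4 to the erythro (7R,8S) isomer, which is removed by chromatography, so at most half of the dimer can become 5. In the conformer of 4 with C8–H eclipsing the exocyclic double bond, attack anti to the aryloxy group gives erythro, so the threo product is the mismatched case and the catalyst must overrule the substrate; in return the other threo enantiomer would need both preferences to fail, which protects the enantiomeric purity of 5. The step also needs O–C8 instead of C–C coupling, which the methoxy groups at C3 and C5 of both rings secure by blocking the ortho carbons, leaving C8–C8' coupling as the main competitor.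

Step 3
Reactants: 5 (1R,2R)-1-(4-hydroxy-3,5-dimethoxyphenyl)-2-{2,6-dimethoxy-4-[(E)-prop-1-enyl]phenoxy}propyl acetate
Product: 6 (1R,2R)-2-{2,6-dimethoxy-4-[(E)-prop-1-enyl]phenoxy}-1-(3,4,5-trimethoxyphenyl)propyl acetate (Compound NP-024268)
Conditions: TMSCHN2 (2 M in hexanes, 3 equiv), toluene–MeOH 4:1, 0 °C to rt, on freshly prepared 5
Reagents that add atoms: trimethylsilyldiazomethane, C[Si](C)(C)C=[N+]=[N-]
Why: Diazoalkane O-methylation of a phenol, in which the phenol protonates the diazo carbon, methanol removes silicon and the methyldiazonium–phenoxide ion pair collapses at once with loss of N2, so no long-lived phenoxide is present to expel the C7 acetate, and C7, C8 and the propenyl group are untouched.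

**Compound list**
1 | 4-allyl-2,6-dimethoxyphenol | C=CCc1cc(OC)c(O)c(OC)c1 | starting material
2 | (E)-2,6-dimethoxy-4-(prop-1-enyl)phenol | C/C=C/c1cc(OC)c(O)c(OC)c1 | intermediate
3 | acetic acid | CC(=O)O | starting material
4 | 4-[(2R)-2-{2,6-dimethoxy-4-[(E)-prop-1-enyl]phenoxy}propylidene]-2,6-dimethoxycyclohexa-2,5-dien-1-one, formed as the racemate; the 8R enantiomer shown is the one that leads to 5 | C/C=C/c1cc(OC)c(O[C@H](C)C=C2C=C(OC)C(=O)C(OC)=C2)c(OC)c1 | intermediate
5 | (1R,2R)-1-(4-hydroxy-3,5-dimethoxyphenyl)-2-{2,6-dimethoxy-4-[(E)-prop-1-enyl]phenoxy}propyl acetate | C/C=C/c1cc(OC)c(O[C@H](C)[C@H](OC(C)=O)c2cc(OC)c(O)c(OC)c2)c(OC)c1 | intermediate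
6 | (1R,2R)-2-{2,6-dimethoxy-4-[(E)-prop-1-enyl]phenoxy}-1-(3,4,5-trimethoxyphenyl)propyl acetate | C/C=C/c1cc(OC)c(O[C@H](C)[C@H](OC(C)=O)c2cc(OC)c(OC)c(OC)c2)c(OC)c1 | target

Total step count: 3. Longest linear sequence: 3 steps (1 → 2 → 5 → 6).

**Steps most likely to fail**

Step 2 (proposed new method). The radical pair may partition toward C8–C8' bond formation. The oxygen attacks either face of C8 without bias, so half of the dimer enters the 8S series. Acetate delivery at C7 must override the substrate's erythro preference in the 8R series and outrun uncatalysed addition. The benzylic acetate para to a free phenol may re-ionise to the quinone methide and scramble C7.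
Fallback, known chemistry, setting out from 2 and coming back at 6 (step 3 is then not needed):
- Mitsunobu reaction of 2 with ethyl (S)-lactate (PPh3, diisopropyl azodicarboxylate, THF) should give, with inversion, ethyl (2R)-2-{2,6-dimethoxy-4-[(E)-prop-1-enyl]phenoxy}propanoate F1.
- MeNH(OMe)·HCl and iPrMgCl at −20 °C convert it into (2R)-2-{2,6-dimethoxy-4-[(E)-prop-1-enyl]phenoxy}-N-methoxy-N-methylpropanamide F2.
- 3,4,5-Trimethoxyphenylmagnesium bromide, followed by a cold acidic quench, gives (2R)-2-{2,6-dimethoxy-4-[(E)-prop-1-enyl]phenoxy}-1-(3,4,5-trimethoxyphenyl)propan-1-one F3.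
- Reduction with catecholborane and (R)-1-methyl-3,3-diphenyltetrahydro-1H,3H-pyrrolo[1,2-c][1,3,2]oxazaborole at −78 °C should give (1R,2R)-2-{2,6-dimethoxy-4-[(E)-prop-1-enyl]phenoxy}-1-(3,4,5-trimethoxyphenyl)propan-1-ol F4. Catalyst control and the Felkin–Anh preference both point to the 7R carbinol, and the alkene is not hydroborated.
- Ac2O, pyridine and 4-dimethylaminopyridine then give 6.

Step 3. A transient phenoxide may expel the C7 acetate, re-forming the quinone methide with loss of the ester or of the C7 configuration, or methylation of the hindered phenol may stall.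
Fallback, setting out from 5 and coming back at 6:
- iBu2AlH (excess, CH2Cl2, −78 °C) cleaves the acetyl group reductively to (1R,2R)-1-(4-hydroxy-3,5-dimethoxyphenyl)-2-{2,6-dimethoxy-4-[(E)-prop-1-enyl]phenoxy}propan-1-ol F5, whose benzylic hydroxyl is a poor leaving group.
- MeI and K2CO3 in acetone then methylate only the phenol, giving the alcohol F4 described above.
- Ac2O, pyridine and 4-dimethylaminopyridine return to 6.

Step 1. Double-bond migration may stop short, or E/Z selectivity may be imperfect, so that Z isomer is carried into the coupling; the free phenol may also slow the catalyst.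
Fallback, setting out from 1 and coming back at 2:
- Ac2O and pyridine give 4-allyl-2,6-dimethoxyphenyl acetate F6.
- PdCl2(MeCN)2 (divalent palladium, 5 mol%, CH2Cl2, rt) isomerises the neutral ester to 2,6-dimethoxy-4-[(E)-prop-1-enyl]phenyl acetate F7, which is freed of Z isomer by crystallisation.
- K2CO3 in MeOH returns 2.

**Further compounds**
F1 | step 2 | ethyl (2R)-2-{2,6-dimethoxy-4-[(E)-prop-1-enyl]phenoxy}propanoate | C/C=C/c1cc(OC)c(O[C@H](C)C(=O)OCC)c(OC)c1
F2 | step 2 | (2R)-2-{2,6-dimethoxy-4-[(E)-prop-1-enyl]phenoxy}-N-methoxy-N-methylpropanamide | C/C=C/c1cc(OC)c(O[C@H](C)C(=O)N(C)OC)c(OC)c1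
F3 | step 2 | (2R)-2-{2,6-dimethoxy-4-[(E)-prop-1-enyl]phenoxy}-1-(3,4,5-trimethoxyphenyl)propan-1-one | C/C=C/c1cc(OC)c(O[C@H](C)C(=O)c2cc(OC)c(OC)c(OC)c2)c(OC)c1
F4 | step 2 | (1R,2R)-2-{2,6-dimethoxy-4-[(E)-prop-1-enyl]phenoxy}-1-(3,4,5-trimethoxyphenyl)propan-1-ol | C/C=C/c1cc(OC)c(O[C@H](C)[C@H](O)c2cc(OC)c(OC)c(OC)c2)c(OC)c1
F5 | step 3 | (1R,2R)-1-(4-hydroxy-3,5-dimethoxyphenyl)-2-{2,6-dimethoxy-4-[(E)-prop-1-enyl]phenoxy}propan-1-ol | C/C=C/c1cc(OC)c(O[C@H](C)[C@H](O)c2cc(OC)c(O)c(OC)c2)c(OC)c1
F6 | step 1 | 4-allyl-2,6-dimethoxyphenyl acetate | C=CCc1cc(OC)c(OC(C)=O)c(OC)c1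
F7 | step 1 | 2,6-dimethoxy-4-[(E)-prop-1-enyl]phenyl acetate | C/C=C/c1cc(OC)c(OC(C)=O)c(OC)c1
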